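## Structural features

The target is a germacranolide: a ten-membered carbocycle (C1–C10) fused trans across C6–C7 to a five-membered α-methylene γ-lactone (O–C6, C7–C11, C11=C13, C12=O). The carbocycle carries a ketone at C1, a Z-trisubstituted alkene C4(Me)=C5, a tertiary carbinol at C10 (methyl and hydroxyl) and an isovalerate on the secondary oxygen at C8. All four stereocentres are R; C6, C7 and C8 are contiguous, and C10 stands 1,3 to C8 across the C9 methylene with the two oxygens anti. The fragile elements are:
- the exocyclic methylene lactone, which is a Michael acceptor and a dipolarophile and makes C7–H vinylogously acidic;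
- the allylic C6–O lactone bond, which acid can ionise;
- the C1/C10 α-ketol, which base can cleave or rearrange;
- the C8 ester.

The real difficulty is to close the medium ring while fixing the fully substituted C10 carbinol, without epimerising C7, moving the exocyclic alkene into the lactone ring or losing the Z geometry at C4=C5. The feature used is the 1,3-dioxygenation C8–O/C9/C10–O: C10 is the aldol carbon of a C8 ketone enolate and a C10 methyl ketone. The ring can therefore be closed at C9–C10, and the new C10 hydroxyl can afterwards direct the reduction at C8.

## Logic of the disconnections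

25 ⇒ 24. The C1 carbonyl is traded for two C1–S bonds of a cyclic dithioacetal. Only with C1 masked is the C10 ketone the single electrophile for the ring closure, and the same group is the acyl-anion handle that builds C1–C10. This removes the α-ketol from every reducing or basic step. The forward unmasking must be fast, must not touch the alkene, and must not set a thiol free next to the methylene lactone.

24 ⇒ 22 + 23. The C8–O acyl bond is cut. The ester is the most base-labile group and is best introduced after all enolate and hydride chemistry. The forward step must acylate the secondary hydroxyl beside a tertiary one, and must come before C1 is unmasked, since a free C8 hydroxyl could form a transannular hemiketal with the C1 ketone.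

22 ⇒ 21. The C8–H bond is cut, giving the C8 ketone. That ketone is what makes C9 an enolate position. The forward reduction must be delivered from the C10 oxygen to give the 1,3-anti diol and must spare the conjugated lactone.

21 ⇒ 20. The C9–C10 bond is cut, which opens the ten-membered ring and removes the C10 stereocentre. This is the only ring bond that is an aldol bond, and the enolate can be generated at C9 alone from a C9 halide. What remains is a monocyclic lactone with two stereocentres. The forward step demands control of the C10 face, selective single-electron reduction of the C–Br bond beside an acyl dithiane and an enoate, and high dilution.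

20 ⇒ 16 + 17. The C8–C9 bond is cut. Adding C9 as a one-carbon unit to a C8 carboxyl gives the halomethyl ketone without any enolisation step. The demand is that acylation of the diazo reagent outruns its cycloaddition to the methylene lactone, and that C7 keeps its configuration.

16 ⇒ 15 ⇒ 9 + 12. After an ester-to-acid change, the C6–C7 bond and the lactone O–C12 bond are cut. One allylation–lactonisation builds both C6 and C7 and the complete methylene lactone from two achiral pieces. The forward step must be anti-selective and enantioface-selective, must choose the aldehyde over the methyl ketone, and the later ester cleavage must leave the lactone and C7 intact.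

12 ⇒ 10. The C–Br bond is cut; the allylic bromide comes from the 1,1-disubstituted alkene by bromination and dehydrobromination.

9 ⇒ 8 ⇒ 6 + 7. After adjusting two oxidation levels, the C1–C10 bond is cut. The dithiane anion adds to a two-carbon aldehyde, and one oxidation then produces the enal and the methyl ketone together. The demands are a dianion (alkoxide plus dithiane carbanion) and retention of the Z geometry in the enal.

6 ⇒ 5 ⇒ 3 + 4 ⇒ 2 ⇒ 1. The C1–S bonds are cut, then C1 is traced to the distal alkene carbon of a commercial Z-configured terpenoid ester. The Z C4=C5 alkene, its methyl group and C2–C3 are bought intact. The demand is regioselective oxidation of the remote alkene.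

## Other disconnections considered

Alternative 1: The ring is cut at C5–C6 and the lactone at O–C12. In the forward direction CrCl2, regenerated at a cathode and assisted by NiCl2, would turn the Z-alkenyl iodide of the open-chain iodo aldehyde A2 into an alkenylchromium species. This adds to the C6 aldehyde, and the new alkoxide closes onto the C12 ester to give the silyl ether A1.
- In favour: chromium-mediated alkenyl–aldehyde closure is the best-documented route to medium rings. It tolerates the free C1 ketone and the C10 hydroxyl, carries the Z geometry in with retention, and makes ring and lactone in one operation.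
- Better than the chosen plan: C8 and C10 are set beforehand by acyclic methods, so C10 does not depend on a macrocyclic transition state. No thioacetal and no diazo reagent are needed.
- Against: A2 holds a formyl group on C7 next to the acrylate, so C7–H is doubly activated and can epimerise or move the alkene into conjugation. The C6 configuration is created during the closure.
- Comparison: on stereochemical risk in the ring-forming step the two plans are equal (one centre each). The mechanism is a two-electron organochromium addition against a single-electron enolate aldol; both need dilution. After closure two steps remain against three here, which is equal in practice. A2, with three stereocentres and an α-ketol in one chain, would need a clearly longer linear sequence.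

Alternative 2: The ring is cut at C8–C9 through a [3,3] retron. In the forward direction the potassium alkoxide of A4 would undergo an anionic oxy-Cope rearrangement to the dienone A3. A4 is the adduct of (R)-isopiperitenone A5 with a vinyl-metal reagent that carries the 4-methoxybenzyloxy group E at its terminus.
- In favour and better than the chosen plan: the ring expansion needs no dilution, is stereospecific through a chair, takes the Z C4=C5 geometry from the cyclohexene, and transfers chirality to C8. It reaches the carbocycle in two or three steps from a chiral-pool ketone.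
- Against: A3 lacks C11–C13, C7 is a bare methylene, C6 is a ketone and C1/C10 is still an alkene. What remains is C7 alkylation in competition with γ-deprotonation of the enone, C6 reduction, lactonisation, face- and site-selective oxidation of the C1(10) alkene to the ketol, and exchange of the ether for the isovalerate.
- Comparison: three stereocentres (C6, C7, C10) would have to be set on a flexible ten-membered ring after closure, against one by reagent control here. The total count would be higher and the late stages less secure.

Alternative 3: The ring is cut at C3–C4. In the forward direction zerovalent palladium would insert into the C4–I bond of the iodo cyclopropanol A7. The cyclopropanol would open to a C3 palladium homoenolate, and reductive elimination would give the amine adduct A6. Quaternisation and elimination then restore the methylene lactone.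
- In favour and better than the chosen plan: the new bond is remote from every stereocentre, so the closure creates none. The C1 ketone appears in the same step without a thioacetal, and the end game is one step. The amine adduct also shields the lactone.
- Against: cyclopropanol cross-coupling is poorly supported as a ten-membered ring closure. β-Hydride elimination of the homoenolate to an enone should compete once reductive elimination is slowed by ring strain. A7 must carry all four stereocentres, the ester, and a cyclopropanol beside the tertiary carbinol through a long linear sequence.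
- Comparison: all stereochemistry precedes the closure there, against one centre set in the closure here. The mechanism is a two-electron palladium cycle against single-electron enolate formation. The route would be longer before the ring closure and shorter after it, so the overall step economy is at best equal.

Key step: step 11

Remark: atom labels C1–C13 follow germacranolide numbering throughout. Assumption: in step 8 the (S,S) ligand is taken to direct the allyl group to the Si face of the aldehyde; if the sense of induction is the reverse, its mirror image is used.

## Route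

Step 1
Reactants: 1 neryl acetate [(2Z)-3,7-dimethylocta-2,6-dien-1-yl acetate]
Product: 2 (2Z)-5-(3,3-dimethyloxiran-2-yl)-3-methylpent-2-en-1-yl acetate (racemic at the oxirane carbon)
Conditions: mCPBA (1.05 equiv), CH2Cl2, 0 °C
Reagents that add atoms: 3-chloroperbenzoic acid, OOC(=O)c1cccc(Cl)c1
Why: Prilezhaev epoxidation; the peracid should choose the remote, more electron-rich trisubstituted alkene because the allylic acetate deactivates the other one. The new oxirane centre is of no consequence since it is cleaved in step 2.

Step 2
Reactants: 2 (2Z)-5-(3,3-dimethyloxiran-2-yl)-3-methylpent-2-en-1-yl acetate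
Product: 3 (2Z)-3-methyl-6-oxohex-2-en-1-yl acetate
Conditions: H5IO6 (1.2 equiv), THF/Et2O, 0 °C
Reagents that add atoms: none
Why: Periodic acid hydrates the epoxide and cleaves the glycol in the same flask (Malaprade-type cleavage), releasing acetone and the aldehyde that becomes C1. The conditions are brief and non-basic, so the Z alkene and the acetate should be untouched.

Step 3
Reactants: 3 (2Z)-3-methyl-6-oxohex-2-en-1-yl acetate; 4 propane-1,3-dithiol
Product: 5 (2Z)-5-(1,3-dithian-2-yl)-3-methylpent-2-en-1-yl acetate
Conditions: BF3·OEt2 (0.2 equiv), CH2Cl2, −20 °C
Reagents that add atoms: none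
Why: Lewis acid-catalysed dithioacetalisation of an unhindered aldehyde is fast at low temperature, where the allylic acetate should not ionise. The dithiane is both the latent C1 carbonyl and the acyl-anion handle for the C1–C10 bond.

Step 4
Reactants: 5 (2Z)-5-(1,3-dithian-2-yl)-3-methylpent-2-en-1-yl acetate
Product: 6 (2Z)-5-(1,3-dithian-2-yl)-3-methylpent-2-en-1-ol
Conditions: K2CO3 (0.2 equiv), MeOH, rt
Reagents that add atoms: none
Why: Base-catalysed methanolysis frees the allylic alcohol, because an acetate would not survive the organolithium of step 5.

Step 5
Reactants: 6 (2Z)-5-(1,3-dithian-2-yl)-3-methylpent-2-en-1-ol; 7 acetaldehyde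
Product: 8 (2Z)-5-[2-(1-hydroxyethyl)-1,3-dithian-2-yl]-3-methylpent-2-en-1-ol (both carbinol epimers)
Conditions: n-BuLi (2.2 equiv), THF, −30 °C; 7 (3 equiv), −78 °C; H2O
Reagents that add atoms: none
Why: Corey–Seebach umpolung; the first equivalent of base gives the alkoxide, the second the 2-lithio-1,3-dithiane, which adds to the aldehyde and forms the C1–C10 bond. The carbinol configuration is irrelevant because it is oxidised in step 6.

Step 6
Reactants: 8 (2Z)-5-[2-(1-hydroxyethyl)-1,3-dithian-2-yl]-3-methylpent-2-en-1-ol
Product: 9 (2Z)-5-(2-acetyl-1,3-dithian-2-yl)-3-methylpent-2-enal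
Conditions: (COCl)2 (3 equiv), DMSO (6 equiv), CH2Cl2, −78 °C; Et3N, −78 → −20 °C
Reagents that add atoms: none
Why: Swern oxidation turns the allylic alcohol into the enal (C6) and the secondary carbinol into the C10 methyl ketone in one operation. Activated dimethyl sulfoxide does not attack thioacetals, and the low temperature should preserve the Z geometry of the enal.

Step 7
Reactants: 10 dimethyl itaconate (dimethyl 2-methylidenebutanedioate)
Product: 12 dimethyl 2-(bromomethyl)fumarate [dimethyl (2Z)-2-(bromomethyl)but-2-enedioate; ester groups trans], via dibromide 11 (not isolated)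
Conditions: Br2 (1.05 equiv), CH2Cl2, 0 °C → rt; Et3N (1.1 equiv), Et2O, 0 °C
Reagents that add atoms: bromine, BrBr
Why: Electrophilic bromination of the 1,1-disubstituted alkene, then dehydrobromination through the ester enolate (E1cB type), gives the allylic bromide with the two esters trans.

Step 8
Reactants: 9 (2Z)-5-(2-acetyl-1,3-dithian-2-yl)-3-methylpent-2-enal; 12 dimethyl 2-(bromomethyl)fumarate
Product: 15 methyl (2R,3S)-2-[(1Z)-4-(2-acetyl-1,3-dithian-2-yl)-2-methylbut-1-en-1-yl]-4-methylidene-5-oxooxolane-3-carboxylate (trans lactone ester), via silyl ether 13 (not isolated), via hydroxy diester 14 (not isolated)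
Conditions: CrCl2 (10 mol %), (S,S)-3,6-di-tert-butyl-1,8-bis(4-isopropyl-4,5-dihydrooxazol-2-yl)-9H-carbazole (12 mol %), Mn powder (2 equiv), TMSCl (1.5 equiv), iPr2NEt (30 mol %), THF, 0 °C → rt; aq citric acid/THF; PPTS (cat.), CH2Cl2, rt
Reagents that add atoms: none
Why: Catalytic enantioselective Nozaki–Hiyama 2-(alkoxycarbonyl)allylation followed by lactonisation; the allylchromium species adds only to the aldehyde, not to the hindered methyl ketone, through a closed chair transition state with the γ-ester and the alkenyl residue equatorial, which should give the anti adduct and hence the trans lactone (C7). The tridentate bis(oxazoline) ligand is expected to direct attack to the Si face of the aldehyde and so set C6 as R. Mild acid then removes the silyl group and closes the five-membered lactone onto the acrylate ester.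

Step 9
Reactants: 15 methyl (2R,3S)-2-[(1Z)-4-(2-acetyl-1,3-dithian-2-yl)-2-methylbut-1-en-1-yl]-4-methylidene-5-oxooxolane-3-carboxylate
Product: 16 (2R,3S)-2-[(1Z)-4-(2-acetyl-1,3-dithian-2-yl)-2-methylbut-1-en-1-yl]-4-methylidene-5-oxooxolane-3-carboxylic acid
Conditions: Me3SnOH (3 equiv), 1,2-dichloroethane, 70 °C; 5% aq HCl, 0 °C
Reagents that add atoms: trimethyltin hydroxide, C[Sn](C)(C)O
Why: Trimethyltin hydroxide cleaves methyl esters by a mild, near-neutral acyl substitution that should leave the epimerisable C7 centre, the methylene lactone and the allylic C6–O bond intact. Any lactone opened on the way can only reclose to the same five-membered ring on acidification.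

Step 10
Reactants: 16 (2R,3S)-2-[(1Z)-4-(2-acetyl-1,3-dithian-2-yl)-2-methylbut-1-en-1-yl]-4-methylidene-5-oxooxolane-3-carboxylic acid; 17 (trimethylsilyl)diazomethane
Product: 20 (4S,5R)-5-[(1Z)-4-(2-acetyl-1,3-dithian-2-yl)-2-methylbut-1-en-1-yl]-4-(2-bromoacetyl)-3-methylideneoxolan-2-one, via acid chloride 18 (not isolated), via diazoketone 19 (not isolated)
Conditions: 1-chloro-N,N,2-trimethylprop-1-en-1-amine (1.2 equiv), CH2Cl2, 0 °C; 17 (2 equiv), MeCN/THF, −10 → 0 °C; 48% aq HBr, −10 °C
Reagents that add atoms: hydrogen bromide, Br
Why: The neutral α-chloroenamine gives the acid chloride without acid or base, acylation of the diazoalkane (first stage of an Arndt–Eistert sequence) gives the diazoketone, and hydrobromination with loss of N2 installs C9 as the bromomethyl ketone. Low temperature and immediate quenching are meant to keep dipolar cycloaddition of the diazo compounds to the methylene lactone from competing.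

Step 11
Reactants: 20 (4S,5R)-5-[(1Z)-4-(2-acetyl-1,3-dithian-2-yl)-2-methylbut-1-en-1-yl]-4-(2-bromoacetyl)-3-methylideneoxolan-2-one
Product: 21 (6R,7S,10R)-10-hydroxy-8-oxogermacra-4Z,11(13)-dien-12,6-olide with C1 as a spiro-1,3-dithiane
Conditions: SmI2 (0.1 M in THF, 2.2 equiv) added over 1 h to 20 (0.003 M in THF), −78 °C, then −40 °C; pH 7 phosphate buffer
Reagents that add atoms: none
Why: Two successive one-electron transfers from SmI2 cleave the C9–Br bond and give the trivalent samarium enolate C8(OSm)=C9 regiospecifically, without any base that could touch the more acidic C7–H. The enolate adds to the C10 ketone through a chair-like transition state in which samarium bridges the enolate and ketone oxygens; the closest known reaction type is the SmI2-promoted intramolecular Reformatsky-type aldol of α-halo carbonyl compounds, which closes medium rings. The ten-membered carbocycle is closed in a 10-(enolendo)-exo-trig mode, C9 attacking the C10 carbonyl whose oxygen stays outside the ring. The new C10 centre should be set by the chelated chair, with the bulky dithiane-bearing C1 equatorial and the methyl axial, on the enolate face that the C7 centre of the trans lactone exposes through its C6 arm; this is expected to give 10R and is the least secure prediction of the route. Chemoselectivity rests on rate: the α-bromo ketone is reduced far faster than the C–S bonds of the acyl dithiane or the enoate, and inverse addition of just two equivalents at −78 °C keeps excess reductant away from them. Conjugate addition of the enolate to C13 would be a 5-endo-trig closure and is disfavoured, while high dilution suppresses intermolecular aldol reaction. A cold, neutral quench should avoid retro-aldol cleavage and β-elimination of the lactone oxygen from the new β-hydroxy ketone, which is taken on without delay.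

Step 12
Reactants: 21 (6R,7S,10R)-10-hydroxy-8-oxogermacra-4Z,11(13)-dien-12,6-olide with C1 as a spiro-1,3-dithiane
Product: 22 (6R,7R,8R,10R)-8,10-dihydroxygermacra-4Z,11(13)-dien-12,6-olide with C1 as a spiro-1,3-dithiane
Conditions: Me4NBH(OAc)3 (5 equiv), MeCN/AcOH (1:1), −30 °C
Reagents that add atoms: none
Why: Evans–Saksena reduction; the C10 hydroxyl exchanges onto boron and hydride is delivered intramolecularly to C8 through a chair transition state, which should give the 1,3-anti diol (C8 R). This mild acyloxyborohydride does not reduce the methylene lactone.

Step 13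
Reactants: 22 (6R,7R,8R,10R)-8,10-dihydroxygermacra-4Z,11(13)-dien-12,6-olide with C1 as a spiro-1,3-dithiane; 23 3-methylbutanoic anhydride (isovaleric anhydride)
Product: 24 (6R,7R,8R,10R)-10-hydroxy-8-(3-methylbutanoyloxy)germacra-4Z,11(13)-dien-12,6-olide with C1 as a spiro-1,3-dithiane
Conditions: 23 (1.5 equiv), DMAP (0.1 equiv), pyridine, CH2Cl2, 0 °C → rt
Reagents that add atoms: none
Why: DMAP-catalysed acylation is selective for the secondary C8 hydroxyl over the tertiary C10 hydroxyl. Acylating before C1 is unmasked also keeps the C8 hydroxyl from forming a transannular hemiketal with the C1 ketone.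

Step 14
Reactants: 24 (6R,7R,8R,10R)-10-hydroxy-8-(3-methylbutanoyloxy)germacra-4Z,11(13)-dien-12,6-olide with C1 as a spiro-1,3-dithiane
Product: 25 (6R,7R,8R,10R)-10-hydroxy-8-(3-methylbutanoyloxy)-1-oxogermacra-4Z,11(13)-dien-12,6-olide (CNP0105188.1)
Conditions: PhI(OCOCF3)2 (1.5 equiv), MeCN/H2O (9:1), 0 °C, 10 min; aq NaHCO3 work-up
Reagents that add atoms: water, O
Why: Oxidative dethioacetalisation with a trivalent iodine reagent; sulfur is activated, water attacks C1 and the sulfur leaves as the cyclic disulfide, so no free thiol is available to add to the methylene lactone. The reaction is fast at 0 °C, and the esters, the trisubstituted alkene and the tertiary alcohol should be tolerated.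

## Compound list

1 | neryl acetate, (2Z)-3,7-dimethylocta-2,6-dien-1-yl acetate | CC(C)=CCC/C(C)=C\COC(C)=O | starting material
2 | (2Z)-5-(3,3-dimethyloxiran-2-yl)-3-methylpent-2-en-1-yl acetate | CC1(C)OC1CC/C(C)=C\COC(C)=O | intermediate
3 | (2Z)-3-methyl-6-oxohex-2-en-1-yl acetate | O=CCC/C(C)=C\COC(C)=O | intermediate
4 | propane-1,3-dithiol | SCCCS | starting material
5 | (2Z)-5-(1,3-dithian-2-yl)-3-methylpent-2-en-1-yl acetate | CC(=O)OC/C=C(/C)CCC1SCCCS1 | intermediate
6 | (2Z)-5-(1,3-dithian-2-yl)-3-methylpent-2-en-1-ol | OC/C=C(/C)CCC1SCCCS1 | intermediate
7 | acetaldehyde | CC=O | starting material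
8 | (2Z)-5-[2-(1-hydroxyethyl)-1,3-dithian-2-yl]-3-methylpent-2-en-1-ol | OC/C=C(/C)CCC1(SCCCS1)C(C)O | intermediate
9 | (2Z)-5-(2-acetyl-1,3-dithian-2-yl)-3-methylpent-2-enal | O=C/C=C(/C)CCC1(SCCCS1)C(C)=O | intermediate
10 | dimethyl itaconate | C=C(CC(=O)OC)C(=O)OC | starting material
11 | dimethyl 2-bromo-2-(bromomethyl)butanedioate | COC(=O)CC(Br)(CBr)C(=O)OC | intermediate
12 | dimethyl 2-(bromomethyl)fumarate, dimethyl (2Z)-2-(bromomethyl)but-2-enedioate | COC(=O)/C=C(\CBr)C(=O)OC | intermediate
13 | dimethyl (2S)-2-[(1R,2Z)-5-(2-acetyl-1,3-dithian-2-yl)-3-methyl-1-(trimethylsilyloxy)pent-2-en-1-yl]-3-methylidenebutanedioate | COC(=O)[C@H]([C@@H](/C=C(/C)CCC1(SCCCS1)C(C)=O)O[Si](C)(C)C)C(=C)C(=O)OC | intermediate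
14 | dimethyl (2S)-2-[(1R,2Z)-5-(2-acetyl-1,3-dithian-2-yl)-1-hydroxy-3-methylpent-2-en-1-yl]-3-methylidenebutanedioate | COC(=O)[C@H]([C@@H](/C=C(/C)CCC1(SCCCS1)C(C)=O)O)C(=C)C(=O)OC | intermediate
15 | methyl (2R,3S)-2-[(1Z)-4-(2-acetyl-1,3-dithian-2-yl)-2-methylbut-1-en-1-yl]-4-methylidene-5-oxooxolane-3-carboxylate | COC(=O)[C@@H]1[C@@H](/C=C(/C)CCC2(SCCCS2)C(C)=O)OC(=O)C1=C | intermediate
16 | (2R,3S)-2-[(1Z)-4-(2-acetyl-1,3-dithian-2-yl)-2-methylbut-1-en-1-yl]-4-methylidene-5-oxooxolane-3-carboxylic acid | OC(=O)[C@@H]1[C@@H](/C=C(/C)CCC2(SCCCS2)C(C)=O)OC(=O)C1=C | intermediate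
17 | (trimethylsilyl)diazomethane | C[Si](C)(C)C=[N+]=[N-] | starting material
18 | (2R,3S)-2-[(1Z)-4-(2-acetyl-1,3-dithian-2-yl)-2-methylbut-1-en-1-yl]-4-methylidene-5-oxooxolane-3-carbonyl chloride | ClC(=O)[C@@H]1[C@@H](/C=C(/C)CCC2(SCCCS2)C(C)=O)OC(=O)C1=C | intermediate
19 | (4S,5R)-5-[(1Z)-4-(2-acetyl-1,3-dithian-2-yl)-2-methylbut-1-en-1-yl]-4-(2-diazoacetyl)-3-methylideneoxolan-2-one | [N-]=[N+]=CC(=O)[C@@H]1[C@@H](/C=C(/C)CCC2(SCCCS2)C(C)=O)OC(=O)C1=C | intermediate
20 | (4S,5R)-5-[(1Z)-4-(2-acetyl-1,3-dithian-2-yl)-2-methylbut-1-en-1-yl]-4-(2-bromoacetyl)-3-methylideneoxolan-2-one | BrCC(=O)[C@@H]1[C@@H](/C=C(/C)CCC2(SCCCS2)C(C)=O)OC(=O)C1=C | intermediate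
21 | (6R,7S,10R)-10-hydroxy-8-oxogermacra-4Z,11(13)-dien-12,6-olide, C1 as spiro-1,3-dithiane | C=C1C(=O)O[C@@H]2/C=C(/C)CCC3(SCCCS3)[C@](C)(O)CC(=O)[C@@H]12 | intermediate
22 | (6R,7R,8R,10R)-8,10-dihydroxygermacra-4Z,11(13)-dien-12,6-olide, C1 as spiro-1,3-dithiane | C=C1C(=O)O[C@@H]2/C=C(/C)CCC3(SCCCS3)[C@](C)(O)C[C@@H](O)[C@@H]12 | intermediate
23 | 3-methylbutanoic anhydride (isovaleric anhydride) | CC(C)CC(=O)OC(=O)CC(C)C | starting material
24 | (6R,7R,8R,10R)-10-hydroxy-8-(3-methylbutanoyloxy)germacra-4Z,11(13)-dien-12,6-olide, C1 as spiro-1,3-dithiane | C=C1C(=O)O[C@@H]2/C=C(/C)CCC3(SCCCS3)[C@](C)(O)C[C@@H](OC(=O)CC(C)C)[C@@H]12 | intermediate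
25 | (6R,7R,8R,10R)-10-hydroxy-8-(3-methylbutanoyloxy)-1-oxogermacra-4Z,11(13)-dien-12,6-olide | C=C1C(=O)O[C@@H]2/C=C(/C)CCC(=O)[C@](C)(O)C[C@@H](OC(=O)CC(C)C)[C@@H]12 | target

## Step count and weak points

Total: 14 steps. Longest linear sequence: 13 steps (steps 1–6 and 8–14, from 1); step 7 is a one-step side branch.

Step 11 (key step). The most likely failure is that the samarium enolate is protonated, or equilibrates toward C7, before it reaches the hindered C10 ketone, which sits next to a fully substituted carbon. That would mean simple loss of bromine and erosion at C7. Also possible are addition to the wrong face of C10 and reductive C–S cleavage beside the C10 ketone if reductant accumulates. The fallback sets out from 20 and returns at 21. Reductive silylation of the bromo ketone (Zn, TMSCl, MeCN) would give the trimethylsilyl enol ether F1. F1 would then be closed at high dilution by a Lewis acid-promoted Mukaiyama aldol addition to the C10 ketone (BF3·OEt2, CH2Cl2, −78 °C), with mild acidic work-up to free the tertiary hydroxyl. This closure runs through an open transition state, so its facial preference is independent of samarium chelation, and no reducing metal is present while the ring forms.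

Step 8. The likely failure is insufficient enantioface or anti selectivity. The Z-β,β-disubstituted enal is a hindered and unusual partner, and the second ester of the bromide can compete for chromium and loosen the chair. The fallback sets out from 9 and returns at 16. An indium-mediated Barbier reaction of 9 with 12 (indium powder, THF/H2O) followed by acid lactonisation would give 15 together with its mirror image, the ent-ester F2, after removal of any cis isomer. An esterase screened for selectivity toward 15 (pH 7 buffer) would then hydrolyse it to 16 and leave F2 behind. The resolution thereby also replaces step 9.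

Step 10. The likely failure is dipolar cycloaddition of the diazoalkane, or of the diazoketone once formed, to the methylene lactone in competition with the slow acylation; loss of C7 configuration through a ketene is a lesser risk. The fallback sets out from 16 and returns at 20. Conjugate addition of benzeneselenolate (PhSeSePh reduced beforehand with NaBH4, EtOH, then AcOH, 0 °C) would mask the lactone as the selenide acid F3. The same three-stage homologation would give the bromo ketone selenide F4. Oxidation at selenium (30% H2O2, THF, 0 °C, no amine) and syn elimination of the selenoxide toward C11–H would restore the exocyclic methylene. Selenium is oxidised much faster than thioacetal sulfur under these conditions.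

Step 12. The likely failure is that the hindered tertiary C10 hydroxyl does not exchange onto boron, or that the ring conformation overrides the chair delivery. Either leads to intermolecular hydride attack with the wrong or mixed facial outcome. The fallback sets out from 21 and returns at 24. Chelation-controlled reduction with catecholborane (THF, −10 °C) would give the 1,3-syn diol F5. A Mitsunobu esterification with 3-methylbutanoic acid (PPh3, DIAD, toluene) would then invert C8 and install the ester together, which also replaces step 13.

Step 14. The likely failure is slow hydrolysis at the doubly hindered C1, which would leave time for the oxidant or activated sulfur species to engage the trisubstituted alkene or the methylene lactone. The fallback sets out from 24 and returns at 25. Dimethylamine (THF, 0 °C) would add to the lactone to give the amine adduct F6. Methyl iodide with CaCO3 in aqueous MeCN would unmask C1 by S-alkylation and hydrolysis while quaternising the nitrogen, giving the ammonium iodide F7. Aqueous NaHCO3 would then eliminate trimethylamine and regenerate the methylene lactone.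

## Further compounds

F1 | step 11 | (4S,5R)-5-[(1Z)-4-(2-acetyl-1,3-dithian-2-yl)-2-methylbut-1-en-1-yl]-3-methylidene-4-[1-(trimethylsilyloxy)ethenyl]oxolan-2-one | C=C(O[Si](C)(C)C)[C@@H]1[C@@H](/C=C(/C)CCC2(SCCCS2)C(C)=O)OC(=O)C1=C
F2 | step 8 | methyl (2S,3R)-2-[(1Z)-4-(2-acetyl-1,3-dithian-2-yl)-2-methylbut-1-en-1-yl]-4-methylidene-5-oxooxolane-3-carboxylate (enantiomer of 15) | COC(=O)[C@H]1[C@H](/C=C(/C)CCC2(SCCCS2)C(C)=O)OC(=O)C1=C
F3 | step 10 | (2R,3S)-2-[(1Z)-4-(2-acetyl-1,3-dithian-2-yl)-2-methylbut-1-en-1-yl]-5-oxo-4-[(phenylselanyl)methyl]oxolane-3-carboxylic acid (C4 epimers) | OC(=O)[C@@H]1[C@@H](/C=C(/C)CCC2(SCCCS2)C(C)=O)OC(=O)C1C[Se]c1ccccc1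
F4 | step 10 | (4S,5R)-5-[(1Z)-4-(2-acetyl-1,3-dithian-2-yl)-2-methylbut-1-en-1-yl]-4-(2-bromoacetyl)-3-[(phenylselanyl)methyl]oxolan-2-one (C3 epimers) | BrCC(=O)[C@@H]1[C@@H](/C=C(/C)CCC2(SCCCS2)C(C)=O)OC(=O)C1C[Se]c1ccccc1
F5 | step 12 | (6R,7R,8S,10R)-8,10-dihydroxygermacra-4Z,11(13)-dien-12,6-olide, C1 as spiro-1,3-dithiane (8-epimer of 22) | C=C1C(=O)O[C@@H]2/C=C(/C)CCC3(SCCCS3)[C@](C)(O)C[C@H](O)[C@@H]12
F6 | step 14 | (11R)-13-(dimethylamino)-11,13-dihydro derivative of 24 | CN(C)C[C@@H]1C(=O)O[C@@H]2/C=C(/C)CCC3(SCCCS3)[C@](C)(O)C[C@@H](OC(=O)CC(C)C)[C@@H]12
F7 | step 14 | (11R)-13-(trimethylammonio)-11,13-dihydro derivative of 25, iodide | C[N+](C)(C)C[C@@H]1C(=O)O[C@@H]2/C=C(/C)CCC(=O)[C@](C)(O)C[C@@H](OC(=O)CC(C)C)[C@@H]12.[I-]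
A1 | alternative 1 | 8-(tert-butyldimethylsilyloxy)-10-hydroxy-1-oxogermacra-4Z,11(13)-dien-12,6-olide, configured as 25 | C=C1C(=O)O[C@@H]2/C=C(/C)CCC(=O)[C@](C)(O)C[C@@H](O[Si](C)(C)C(C)(C)C)[C@@H]12
A2 | alternative 1 | methyl (10Z)-4-(tert-butyldimethylsilyloxy)-3-formyl-6-hydroxy-11-iodo-6,10-dimethyl-2-methylidene-7-oxoundec-10-enoate, configured as A1 | I/C=C(/C)CCC(=O)[C@](C)(O)C[C@@H](O[Si](C)(C)C(C)(C)C)[C@@H](C(=C)C(=O)OC)C=O
A3 | alternative 2 | (8R)-8-(4-methoxybenzyloxy)-4,10-dimethylcyclodeca-4Z,1(10)E-dien-6-one (germacrane numbering) | C1/C(C)=C\C(=O)C[C@H](OCc2ccc(OC)cc2)C/C(C)=C/C1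
A4 | alternative 2 | (1R,6R)-1-[(E)-2-(4-methoxybenzyloxy)ethenyl]-3-methyl-6-(prop-1-en-2-yl)cyclohex-2-en-1-ol | CC1=C[C@](O)(/C=C/OCc2ccc(OC)cc2)[C@H](CC1)C(C)=C
A5 | alternative 2 | (R)-isopiperitenone, (6R)-3-methyl-6-(prop-1-en-2-yl)cyclohex-2-en-1-one | CC1=CC(=O)[C@H](CC1)C(C)=C
A6 | alternative 3 | (11R)-13-(dimethylamino)-11,13-dihydro derivative of 25 | CN(C)C[C@@H]1C(=O)O[C@@H]2/C=C(/C)CCC(=O)[C@](C)(O)C[C@@H](OC(=O)CC(C)C)[C@@H]12
A7 | alternative 3 | 3-[(dimethylamino)methyl]-4-[3-hydroxy-3-(1-hydroxycyclopropyl)-1-(3-methylbutanoyloxy)butyl]-5-[(1Z)-2-iodoprop-1-en-1-yl]oxolan-2-one, configured as A6 | OC1(CC1)[C@](C)(O)C[C@@H](OC(=O)CC(C)C)[C@H]2[C@H](CN(C)C)C(=O)O[C@@H]2/C=C(/C)I
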